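**Retrosynthetic overview**

1. Position labels follow elemane numbering: C10 is the quaternary carbon (vinyl C1=C2, C14H2OH), C9 the ring CH2, C8 the acyloxy carbon, C7 and C6 the lactone ring-fusion carbons, C5 carries C4(=C3H2)C15H2OH, and C11, C12, C13 are the lactone α-carbon, carbonyl and exo-methylene.
2. The C8 ester is cut last: core alcohol 27 plus (Z)-acid 33, which comes from crotonaldehyde by α-iodination and palladium-catalysed carbonylation.
3. The γ-lactone is the second ring: the C6 hydroxyl closes onto the C12 ester, then C13 is added by Eschenmoser methylenation.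
4. The cyclohexane is the first ring: a palladium-catalysed umpolung allylation of the C6 aldehyde by a 2-alkylidene-1,3-diol forms C5–C6, sets C5 and C6, and frees the C15 hydroxyl.
5. The open chain comes from an Evans syn-aldol (C7–C8) and a copper-catalysed enantioselective SN2′ coupling (C5–C10, quaternary C10 with its vinyl group).

Assumption: operations run in one flask without isolation count as one step; TBS, TBDPS and Bpin stand for tert-butyldimethylsilyl, tert-butyldiphenylsilyl and 4,4,5,5-tetramethyl-1,3,2-dioxaborolan-2-yl.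

**Route**

Step 1
Reactants: 1 methyl 4-hydroxybut-2-ynoate
Product: 2 methyl 4-(TBDPS-oxy)but-2-ynoate
Conditions: TBDPSCl, imidazole, CH2Cl2, 0 °C → rt
Reagents that add atoms: tert-butyl(chloro)diphenylsilane, CC(C)(C)[Si](Cl)(c1ccccc1)c1ccccc1
Why: Standard silylation of the primary alcohol protects the future C14 hydroxyl with a group that survives every later acidic and basic step.

Step 2
Reactants: 2 methyl 4-(TBDPS-oxy)but-2-ynoate; 3 (1,3-dioxolan-2-ylmethyl)magnesium bromide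
Product: 4 methyl (2Z)-3-[(TBDPS-oxy)methyl]-4-(1,3-dioxolan-2-yl)but-2-enoate
Conditions: 3 (2.0 equiv), CuBr·SMe2 (1.0 equiv), THF, −78 °C; NH4Cl (aq), −78 °C
Reagents that add atoms: none
Why: Organocopper conjugate addition (syn-carbocupration) to the ynoate puts the new carbon and the proton on the same side, which fixes the Z alkene (ester cis to CH2OTBDPS) when quenched cold.

Step 3
Reactants: 4 methyl (2Z)-3-[(TBDPS-oxy)methyl]-4-(1,3-dioxolan-2-yl)but-2-enoate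
Product: 5 (2Z)-3-[(TBDPS-oxy)methyl]-4-(1,3-dioxolan-2-yl)but-2-en-1-ol
Conditions: i-Bu2AlH (2.5 equiv), CH2Cl2, −78 °C; aq. potassium sodium tartrate
Reagents that add atoms: none
Why: Hydride reduction of the conjugated ester gives the allylic alcohol without touching the acetal, the silyl ether or the alkene geometry.

Step 4
Reactants: 5 (2Z)-3-[(TBDPS-oxy)methyl]-4-(1,3-dioxolan-2-yl)but-2-en-1-ol
Product: 6 (2Z)-3-[(TBDPS-oxy)methyl]-4-(1,3-dioxolan-2-yl)but-2-en-1-yl diethyl phosphate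
Conditions: ClP(O)(OEt)2, Et3N, DMAP (cat.), CH2Cl2, 0 °C
Reagents that add atoms: diethyl chlorophosphate, CCOP(=O)(Cl)OCC
Why: Phosphorylation turns the primary allylic alcohol into the leaving group needed for copper-catalysed SN2′ substitution.

Step 5
Reactants: 7 2-amino-2-(hydroxymethyl)propane-1,3-diol
Product: 8 (5-amino-2,2-dimethyl-1,3-dioxan-5-yl)methanol
Conditions: 2,2-dimethoxypropane, TsOH·H2O (1.05 equiv), DMF, rt; then Et3N
Reagents that add atoms: 2,2-dimethoxypropane, COC(C)(C)OC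
Why: Acid-catalysed transketalisation closes the six-membered acetonide on two of the three equivalent hydroxymethyl groups while the amine is held as its salt.

Step 6
Reactants: 8 (5-amino-2,2-dimethyl-1,3-dioxan-5-yl)methanol
Product: 9 2,2-dimethyl-1,3-dioxan-5-one
Conditions: NaIO4, KH2PO4, H2O, 0 °C → rt
Reagents that add atoms: water, O
Why: Periodate cleavage of the vicinal amino alcohol removes the extra carbon as formaldehyde and leaves the protected dihydroxyacetone.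

Step 7
Reactants: 9 2,2-dimethyl-1,3-dioxan-5-one
Product: 10 2-[(2,2-dimethyl-1,3-dioxan-5-ylidene)methyl]-4,4,5,5-tetramethyl-1,3,2-dioxaborolane
Conditions: CH2(Bpin)2, lithium 2,2,6,6-tetramethylpiperidide, THF, 0 °C; then 9, 0 °C → rt
Reagents that add atoms: bis(4,4,5,5-tetramethyl-1,3,2-dioxaborolan-2-yl)methane, CC1(C)OB(CB2OC(C)(C)C(C)(C)O2)OC1(C)C
Why: Boron–Wittig olefination of the symmetric ketone gives the alkenyl boronate (future C5) with no E/Z issue.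

Step 8
Reactants: 6 (2Z)-3-[(TBDPS-oxy)methyl]-4-(1,3-dioxolan-2-yl)but-2-en-1-yl diethyl phosphate; 10 2-[(2,2-dimethyl-1,3-dioxan-5-ylidene)methyl]-4,4,5,5-tetramethyl-1,3,2-dioxaborolane
Product: 11 2-{(2R)-2-[(TBDPS-oxy)methyl]-2-[(2,2-dimethyl-1,3-dioxan-5-ylidene)methyl]but-3-en-1-yl}-1,3-dioxolane
Conditions: CuCl (10 mol %), chiral sulfonate-bearing imidazolinium salt (carbene precursor, 11 mol %, enantiomer that gives the R centre), NaOMe (1.5 equiv), THF, 22 °C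
Reagents that add atoms: none
Why: Copper–carbene-catalysed enantioselective allylic substitution transfers the alkenyl group from boron to the disubstituted alkene carbon in the SN2′ sense, forming the C5–C10 bond, the vinyl group and the quaternary stereocentre C10 (R) under catalyst control on the geometrically pure Z phosphate.

Step 9
Reactants: 11 2-{(2R)-2-[(TBDPS-oxy)methyl]-2-[(2,2-dimethyl-1,3-dioxan-5-ylidene)methyl]but-3-en-1-yl}-1,3-dioxolane
Product: 12 (3R)-3-[(TBDPS-oxy)methyl]-3-[(2,2-dimethyl-1,3-dioxan-5-ylidene)methyl]pent-4-enal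
Conditions: TESOTf, 2,4,6-collidine, CH2Cl2, 0 °C; then H2O
Reagents that add atoms: water, O
Why: Silyl triflate/collidine deprotection cleaves the aldehyde acetal through a pyridinium intermediate and leaves the ketone-derived acetonide and the silyl ether intact, releasing the C8 aldehyde.

Step 10
Reactants: 13 succinic anhydride
Product: 14 4-tert-butoxy-4-oxobutanoic acid
Conditions: t-BuOH, N-hydroxysuccinimide (cat.), DMAP (cat.), Et3N, toluene, reflux
Reagents that add atoms: tert-butanol, CC(C)(C)O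
Why: Alcoholysis of the anhydride gives the mono-tert-butyl ester, whose bulk later prevents early lactonisation onto the C8 hydroxyl.

Step 11
Reactants: 14 4-tert-butoxy-4-oxobutanoic acid
Product: 15 tert-butyl 4-[(4R)-4-benzyl-2-oxo-1,3-oxazolidin-3-yl]-4-oxobutanoate
Conditions: t-BuCOCl, Et3N, THF, −20 °C; then LiCl, (4R)-4-benzyl-1,3-oxazolidin-2-one, rt
Reagents that add atoms: (4R)-4-benzyl-1,3-oxazolidin-2-one, O=C1OC[C@@H](Cc2ccccc2)N1
Why: Mixed-anhydride N-acylation attaches the Evans auxiliary that will control C7 and C8.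

Step 12
Reactants: 12 (3R)-3-[(TBDPS-oxy)methyl]-3-[(2,2-dimethyl-1,3-dioxan-5-ylidene)methyl]pent-4-enal; 15 tert-butyl 4-[(4R)-4-benzyl-2-oxo-1,3-oxazolidin-3-yl]-4-oxobutanoate
Product: 16 tert-butyl (3R,4S,6R)-3-{[(4R)-4-benzyl-2-oxo-1,3-oxazolidin-3-yl]carbonyl}-6-[(TBDPS-oxy)methyl]-6-[(2,2-dimethyl-1,3-dioxan-5-ylidene)methyl]-4-hydroxyoct-7-enoate
Conditions: 15, n-Bu2BOTf, i-Pr2NEt, CH2Cl2, −78 → 0 °C; then 12, −78 → 0 °C; pH 7 buffer, MeOH, H2O2
Reagents that add atoms: none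
Why: The Evans syn-aldol of the Z boron enolate through a Zimmerman–Traxler chair forms C7–C8 and sets C7 (R) and C8 (S) by auxiliary control, independent of the remote C10 centre.

Step 13
Reactants: 16 tert-butyl (3R,4S,6R)-3-{[(4R)-4-benzyl-2-oxo-1,3-oxazolidin-3-yl]carbonyl}-6-[(TBDPS-oxy)methyl]-6-[(2,2-dimethyl-1,3-dioxan-5-ylidene)methyl]-4-hydroxyoct-7-enoate
Product: 17 tert-butyl (3R,4S,6R)-3-{[(4R)-4-benzyl-2-oxo-1,3-oxazolidin-3-yl]carbonyl}-4-(TBS-oxy)-6-[(TBDPS-oxy)methyl]-6-[(2,2-dimethyl-1,3-dioxan-5-ylidene)methyl]oct-7-enoate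
Conditions: TBSOTf, 2,6-lutidine, CH2Cl2, −78 → 0 °C
Reagents that add atoms: tert-butyldimethylsilyl trifluoromethanesulfonate, CC(C)(C)[Si](C)(C)OS(=O)(=O)C(F)(F)F
Why: Silylation at low temperature protects the C8 hydroxyl (blocking retro-aldol and later translactonisation) without cleaving the tert-butyl ester.

Step 14
Reactants: 17 tert-butyl (3R,4S,6R)-3-{[(4R)-4-benzyl-2-oxo-1,3-oxazolidin-3-yl]carbonyl}-4-(TBS-oxy)-6-[(TBDPS-oxy)methyl]-6-[(2,2-dimethyl-1,3-dioxan-5-ylidene)methyl]oct-7-enoate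
Product: 18 tert-butyl (3S,4S,6R)-4-(TBS-oxy)-6-[(TBDPS-oxy)methyl]-6-[(2,2-dimethyl-1,3-dioxan-5-ylidene)methyl]-3-(hydroxymethyl)oct-7-enoate
Conditions: LiBH4, MeOH (1 equiv), THF, 0 °C
Reagents that add atoms: none
Why: Borohydride cleaves the activated imide carbonyl reductively to the C6 primary alcohol much faster than it attacks the tert-butyl ester, and the auxiliary is recovered.

Step 15
Reactants: 18 tert-butyl (3S,4S,6R)-4-(TBS-oxy)-6-[(TBDPS-oxy)methyl]-6-[(2,2-dimethyl-1,3-dioxan-5-ylidene)methyl]-3-(hydroxymethyl)oct-7-enoate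
Product: 19 tert-butyl (3R,4S,6R)-4-(TBS-oxy)-6-[(TBDPS-oxy)methyl]-6-[(2,2-dimethyl-1,3-dioxan-5-ylidene)methyl]-3-formyloct-7-enoate
Conditions: Dess–Martin periodinane, NaHCO3, CH2Cl2, 0 °C → rt
Reagents that add atoms: none
Why: Buffered Dess–Martin oxidation gives the C6 aldehyde without epimerising the adjacent C7 centre; the aldehyde is carried on directly.

Step 16
Reactants: 19 tert-butyl (3R,4S,6R)-4-(TBS-oxy)-6-[(TBDPS-oxy)methyl]-6-[(2,2-dimethyl-1,3-dioxan-5-ylidene)methyl]-3-formyloct-7-enoate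
Product: 20 tert-butyl (3R,4S,6R)-4-(TBS-oxy)-6-[(TBDPS-oxy)methyl]-3-formyl-6-[3-hydroxy-2-(hydroxymethyl)prop-1-en-1-yl]oct-7-enoate
Conditions: AcOH/H2O (4:1), rt
Reagents that add atoms: none
Why: Mild aqueous acid hydrolyses the six-membered acetonide to the 2-alkylidene-1,3-diol while the secondary TBS ether, the TBDPS ether and the tert-butyl ester stay in place.

Step 17
Reactants: 20 tert-butyl (3R,4S,6R)-4-(TBS-oxy)-6-[(TBDPS-oxy)methyl]-3-formyl-6-[3-hydroxy-2-(hydroxymethyl)prop-1-en-1-yl]oct-7-enoate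
Product: 22 (3aS,4S,6R,7S,7aR)-4-(TBS-oxy)-6-[(TBDPS-oxy)methyl]-6-ethenyl-7-(3-hydroxyprop-1-en-2-yl)hexahydro-1-benzofuran-2(3H)-one, via hydroxy tert-butyl ester 21 (not isolated)
Conditions: Pd(OAc)2 (10 mol %), P(n-Bu)3 (30 mol %), Et3B (3 equiv), degassed THF, rt; NaHCO3 (aq) work-up; then camphorsulfonic acid (20 mol %), toluene, 60 °C
Reagents that add atoms: none
Why: Proposed new method: zerovalent palladium (formed from Pd(OAc)2 and P(n-Bu)3) ionises one of the two equivalent allylic C–O bonds after Et3B coordination, allyl/ethyl exchange with Et3B gives a primary allyl–BEt2, and its γ-carbon (C5) adds to the C6 aldehyde through a trans-decalin-like chair with the C7 and C8 substituents equatorial, so the cyclohexane ring, the C5–C6 bond and the trans C5 (S)/C6 (R) centres form at once while the second allylic oxygen remains as the free C15 hydroxyl, and acid then closes the trans-fused γ-lactone from the C6 hydroxyl onto the tert-butyl ester; the closest known reaction type is the intermolecular palladium/triethylborane umpolung allylation of aldehydes with allylic alcohols (Tamaru allylation) together with intramolecular allylborations, not yet shown as a ring closure with a γ-substituted bis-allylic diol donor.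

Step 18
Reactants: 22 (3aS,4S,6R,7S,7aR)-4-(TBS-oxy)-6-[(TBDPS-oxy)methyl]-6-ethenyl-7-(3-hydroxyprop-1-en-2-yl)hexahydro-1-benzofuran-2(3H)-one
Product: 23 (3aS,4S,6R,7S,7aR)-4-(TBS-oxy)-6-[(TBDPS-oxy)methyl]-7-[3-(TBDPS-oxy)prop-1-en-2-yl]-6-ethenylhexahydro-1-benzofuran-2(3H)-one
Conditions: TBDPSCl, imidazole, DMF, rt
Reagents that add atoms: tert-butyl(chloro)diphenylsilane, CC(C)(C)[Si](Cl)(c1ccccc1)c1ccccc1
Why: Silylation of the only free hydroxyl (C15) leaves C8–OTBS as the one silyl ether that can later be removed selectively.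

Step 19
Reactants: 23 (3aS,4S,6R,7S,7aR)-4-(TBS-oxy)-6-[(TBDPS-oxy)methyl]-7-[3-(TBDPS-oxy)prop-1-en-2-yl]-6-ethenylhexahydro-1-benzofuran-2(3H)-one
Product: 26 (3aS,4S,6R,7S,7aR)-4-(TBS-oxy)-6-[(TBDPS-oxy)methyl]-7-[3-(TBDPS-oxy)prop-1-en-2-yl]-6-ethenyl-3-methylidenehexahydro-1-benzofuran-2(3H)-one, via Mannich base 24 (not isolated), via trimethylammonium iodide 25 (not isolated)
Conditions: LiN(i-Pr)2, THF, −78 °C; CH2=NMe2+ I−, −78 °C → rt; then MeI, MeOH, rt; then NaHCO3 (aq), CH2Cl2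
Reagents that add atoms: N,N-dimethylmethaniminium iodide (Eschenmoser's salt), C=[N+](C)C.[I-]; iodomethane, CI (enters only intermediate 25)
Why: Eschenmoser α-methylenation (lactone enolate Mannich reaction, N-methylation, β-elimination) installs C13 on the trans-fused lactone with every hydroxyl masked, so no alkoxide can attack the lactone.

Step 20
Reactants: 26 (3aS,4S,6R,7S,7aR)-4-(TBS-oxy)-6-[(TBDPS-oxy)methyl]-7-[3-(TBDPS-oxy)prop-1-en-2-yl]-6-ethenyl-3-methylidenehexahydro-1-benzofuran-2(3H)-one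
Product: 27 (3aR,4S,6R,7S,7aR)-6-[(TBDPS-oxy)methyl]-7-[3-(TBDPS-oxy)prop-1-en-2-yl]-6-ethenyl-4-hydroxy-3-methylidenehexahydro-1-benzofuran-2(3H)-one
Conditions: HF·pyridine, pyridine, THF, 0 °C → rt
Reagents that add atoms: none
Why: Buffered fluoride removes the secondary TBS ether much faster than the two primary TBDPS ethers, freeing only the C8 hydroxyl under non-basic conditions that cannot move the lactone.

Step 21
Reactants: 28 (2E)-but-2-enal
Product: 29 (2Z)-2-iodobut-2-enal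
Conditions: I2, K2CO3, DMAP (20 mol %), THF/H2O (1:1), rt
Reagents that add atoms: iodine, II
Why: Amine-catalysed α-iodination (conjugate addition, iodination, elimination) gives the thermodynamic Z isomer with iodine cis to the methyl group.

Step 22
Reactants: 29 (2Z)-2-iodobut-2-enal
Product: 30 (2Z)-2-iodobut-2-en-1-ol
Conditions: NaBH4, CeCl3·7H2O, MeOH, 0 °C
Reagents that add atoms: none
Why: Luche 1,2-reduction gives the allylic alcohol without touching the vinyl iodide or its geometry.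

Step 23
Reactants: 30 (2Z)-2-iodobut-2-en-1-ol
Product: 31 tert-butyl{[(2Z)-2-iodobut-2-en-1-yl]oxy}dimethylsilane
Conditions: TBSCl, imidazole, CH2Cl2, rt
Reagents that add atoms: tert-butyl(chloro)dimethylsilane, CC(C)(C)[Si](C)(C)Cl
Why: Silylation blocks the hydroxyl so that carbonylation cannot close to a β-lactone.

Step 24
Reactants: 31 tert-butyl{[(2Z)-2-iodobut-2-en-1-yl]oxy}dimethylsilane
Product: 32 methyl (2Z)-2-[(TBS-oxy)methyl]but-2-enoate
Conditions: Pd(OAc)2 (5 mol %), PPh3 (10 mol %), CO (1 atm), MeOH, Et3N, DMF, 50 °C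
Reagents that add atoms: carbon monoxide, [C-]#[O+]; methanol, CO
Why: Palladium-catalysed alkoxycarbonylation replaces iodine by the ester with retention of alkene geometry, placing the carbonyl cis to the methyl group (Z).

Step 25
Reactants: 32 methyl (2Z)-2-[(TBS-oxy)methyl]but-2-enoate
Product: 33 (2Z)-2-[(TBS-oxy)methyl]but-2-enoic acid
Conditions: LiOH·H2O, THF/MeOH/H2O, 0 °C → rt; then HCl (1 M) to pH 4 at 0 °C
Reagents that add atoms: lithium hydroxide, [Li+].[OH-]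
Why: Cold saponification frees the acid without Z to E isomerisation or loss of the silyl ether.

Step 26
Reactants: 27 (3aR,4S,6R,7S,7aR)-6-[(TBDPS-oxy)methyl]-7-[3-(TBDPS-oxy)prop-1-en-2-yl]-6-ethenyl-4-hydroxy-3-methylidenehexahydro-1-benzofuran-2(3H)-one; 33 (2Z)-2-[(TBS-oxy)methyl]but-2-enoic acid
Product: 34 (3aR,4S,6R,7S,7aR)-6-[(TBDPS-oxy)methyl]-7-[3-(TBDPS-oxy)prop-1-en-2-yl]-6-ethenyl-3-methylidene-2-oxooctahydro-1-benzofuran-4-yl (2Z)-2-[(TBS-oxy)methyl]but-2-enoate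
Conditions: 33, 2,4,6-trichlorobenzoyl chloride, Et3N, toluene, rt; then 27, DMAP, rt
Reagents that add atoms: none
Why: Yamaguchi esterification through the mixed anhydride acylates the hindered equatorial C8 hydroxyl with retention at C8, and room temperature limits Z to E isomerisation of the acyl group.

Step 27
Reactants: 34 (3aR,4S,6R,7S,7aR)-6-[(TBDPS-oxy)methyl]-7-[3-(TBDPS-oxy)prop-1-en-2-yl]-6-ethenyl-3-methylidene-2-oxooctahydro-1-benzofuran-4-yl (2Z)-2-[(TBS-oxy)methyl]but-2-enoate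
Product: 35 (3aR,4S,6R,7S,7aR)-6-ethenyl-6-(hydroxymethyl)-7-(3-hydroxyprop-1-en-2-yl)-3-methylidene-2-oxooctahydro-1-benzofuran-4-yl (2Z)-2-(hydroxymethyl)but-2-enoate
Conditions: Bu4NF, AcOH (1:1), THF, 0 °C → rt
Reagents that add atoms: none
Why: Acetic-acid-buffered fluoride removes all three silyl ethers without acyl migration or conjugate addition to the methylene lactone, giving the target.

**Compound list**

1 | methyl 4-hydroxybut-2-ynoate | COC(=O)C#CCO | starting material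
2 | methyl 4-(TBDPS-oxy)but-2-ynoate | COC(=O)C#CCO[Si](c1ccccc1)(c1ccccc1)C(C)(C)C | intermediate
3 | (1,3-dioxolan-2-ylmethyl)magnesium bromide | Br[Mg]CC1OCCO1 | starting material
4 | methyl (2Z)-3-[(TBDPS-oxy)methyl]-4-(1,3-dioxolan-2-yl)but-2-enoate | COC(=O)/C=C(\CO[Si](c1ccccc1)(c1ccccc1)C(C)(C)C)CC1OCCO1 | intermediate
5 | (2Z)-3-[(TBDPS-oxy)methyl]-4-(1,3-dioxolan-2-yl)but-2-en-1-ol | OC/C=C(\CO[Si](c1ccccc1)(c1ccccc1)C(C)(C)C)CC1OCCO1 | intermediate
6 | (2Z)-3-[(TBDPS-oxy)methyl]-4-(1,3-dioxolan-2-yl)but-2-en-1-yl diethyl phosphate | CCOP(=O)(OCC)OC/C=C(\CO[Si](c1ccccc1)(c1ccccc1)C(C)(C)C)CC1OCCO1 | intermediate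
7 | 2-amino-2-(hydroxymethyl)propane-1,3-diol | NC(CO)(CO)CO | starting material
8 | (5-amino-2,2-dimethyl-1,3-dioxan-5-yl)methanol | CC1(C)OCC(N)(CO)CO1 | intermediate
9 | 2,2-dimethyl-1,3-dioxan-5-one | CC1(C)OCC(=O)CO1 | intermediate
10 | 2-[(2,2-dimethyl-1,3-dioxan-5-ylidene)methyl]-4,4,5,5-tetramethyl-1,3,2-dioxaborolane | CC1(C)OCC(=CB2OC(C)(C)C(C)(C)O2)CO1 | intermediate
11 | 2-{(2R)-2-[(TBDPS-oxy)methyl]-2-[(2,2-dimethyl-1,3-dioxan-5-ylidene)methyl]but-3-en-1-yl}-1,3-dioxolane | C=C[C@](C=C1COC(C)(C)OC1)(CO[Si](c1ccccc1)(c1ccccc1)C(C)(C)C)CC1OCCO1 | intermediate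
12 | (3R)-3-[(TBDPS-oxy)methyl]-3-[(2,2-dimethyl-1,3-dioxan-5-ylidene)methyl]pent-4-enal | C=C[C@](C=C1COC(C)(C)OC1)(CO[Si](c1ccccc1)(c1ccccc1)C(C)(C)C)CC=O | intermediate
13 | succinic anhydride | O=C1CCC(=O)O1 | starting material
14 | 4-tert-butoxy-4-oxobutanoic acid | CC(C)(C)OC(=O)CCC(=O)O | intermediate
15 | tert-butyl 4-[(4R)-4-benzyl-2-oxo-1,3-oxazolidin-3-yl]-4-oxobutanoate | CC(C)(C)OC(=O)CCC(=O)N1C(=O)OC[C@H]1Cc1ccccc1 | intermediate
16 | tert-butyl (3R,4S,6R)-3-{[(4R)-4-benzyl-2-oxo-1,3-oxazolidin-3-yl]carbonyl}-6-[(TBDPS-oxy)methyl]-6-[(2,2-dimethyl-1,3-dioxan-5-ylidene)methyl]-4-hydroxyoct-7-enoate | C=C[C@](C=C1COC(C)(C)OC1)(CO[Si](c1ccccc1)(c1ccccc1)C(C)(C)C)C[C@H](O)[C@@H](CC(=O)OC(C)(C)C)C(=O)N1C(=O)OC[C@H]1Cc1ccccc1 | intermediate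
17 | tert-butyl (3R,4S,6R)-3-{[(4R)-4-benzyl-2-oxo-1,3-oxazolidin-3-yl]carbonyl}-4-(TBS-oxy)-6-[(TBDPS-oxy)methyl]-6-[(2,2-dimethyl-1,3-dioxan-5-ylidene)methyl]oct-7-enoate | C=C[C@](C=C1COC(C)(C)OC1)(CO[Si](c1ccccc1)(c1ccccc1)C(C)(C)C)C[C@H](O[Si](C)(C)C(C)(C)C)[C@@H](CC(=O)OC(C)(C)C)C(=O)N1C(=O)OC[C@H]1Cc1ccccc1 | intermediate
18 | tert-butyl (3S,4S,6R)-4-(TBS-oxy)-6-[(TBDPS-oxy)methyl]-6-[(2,2-dimethyl-1,3-dioxan-5-ylidene)methyl]-3-(hydroxymethyl)oct-7-enoate | C=C[C@](C=C1COC(C)(C)OC1)(CO[Si](c1ccccc1)(c1ccccc1)C(C)(C)C)C[C@H](O[Si](C)(C)C(C)(C)C)[C@@H](CC(=O)OC(C)(C)C)CO | intermediate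
19 | tert-butyl (3R,4S,6R)-4-(TBS-oxy)-6-[(TBDPS-oxy)methyl]-6-[(2,2-dimethyl-1,3-dioxan-5-ylidene)methyl]-3-formyloct-7-enoate | C=C[C@](C=C1COC(C)(C)OC1)(CO[Si](c1ccccc1)(c1ccccc1)C(C)(C)C)C[C@H](O[Si](C)(C)C(C)(C)C)[C@@H](CC(=O)OC(C)(C)C)C=O | intermediate
20 | tert-butyl (3R,4S,6R)-4-(TBS-oxy)-6-[(TBDPS-oxy)methyl]-3-formyl-6-[3-hydroxy-2-(hydroxymethyl)prop-1-en-1-yl]oct-7-enoate | C=C[C@](C=C(CO)CO)(CO[Si](c1ccccc1)(c1ccccc1)C(C)(C)C)C[C@H](O[Si](C)(C)C(C)(C)C)[C@@H](CC(=O)OC(C)(C)C)C=O | intermediate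
21 | tert-butyl 2-[(1S,2R,3S,4R,6S)-6-(TBS-oxy)-4-[(TBDPS-oxy)methyl]-4-ethenyl-2-hydroxy-3-(3-hydroxyprop-1-en-2-yl)cyclohexyl]acetate | C=C[C@]1(CO[Si](c2ccccc2)(c2ccccc2)C(C)(C)C)C[C@H](O[Si](C)(C)C(C)(C)C)[C@@H](CC(=O)OC(C)(C)C)[C@H](O)[C@H]1C(=C)CO | intermediate
22 | (3aS,4S,6R,7S,7aR)-4-(TBS-oxy)-6-[(TBDPS-oxy)methyl]-6-ethenyl-7-(3-hydroxyprop-1-en-2-yl)hexahydro-1-benzofuran-2(3H)-one | C=C[C@]1(CO[Si](c2ccccc2)(c2ccccc2)C(C)(C)C)C[C@H](O[Si](C)(C)C(C)(C)C)[C@H]2CC(=O)O[C@@H]2[C@H]1C(=C)CO | intermediate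
23 | (3aS,4S,6R,7S,7aR)-4-(TBS-oxy)-6-[(TBDPS-oxy)methyl]-7-[3-(TBDPS-oxy)prop-1-en-2-yl]-6-ethenylhexahydro-1-benzofuran-2(3H)-one | C=C[C@]1(CO[Si](c2ccccc2)(c2ccccc2)C(C)(C)C)C[C@H](O[Si](C)(C)C(C)(C)C)[C@H]2CC(=O)O[C@@H]2[C@H]1C(=C)CO[Si](c2ccccc2)(c2ccccc2)C(C)(C)C | intermediate
24 | 3-[(dimethylamino)methyl] derivative of 23 (both C3 epimers) | C=C[C@]1(CO[Si](c2ccccc2)(c2ccccc2)C(C)(C)C)C[C@H](O[Si](C)(C)C(C)(C)C)[C@H]2C(CN(C)C)C(=O)O[C@@H]2[C@H]1C(=C)CO[Si](c2ccccc2)(c2ccccc2)C(C)(C)C | intermediate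
25 | N-methyl quaternary ammonium iodide of 24 | C=C[C@]1(CO[Si](c2ccccc2)(c2ccccc2)C(C)(C)C)C[C@H](O[Si](C)(C)C(C)(C)C)[C@H]2C(C[N+](C)(C)C)C(=O)O[C@@H]2[C@H]1C(=C)CO[Si](c2ccccc2)(c2ccccc2)C(C)(C)C.[I-] | intermediate
26 | (3aS,4S,6R,7S,7aR)-4-(TBS-oxy)-6-[(TBDPS-oxy)methyl]-7-[3-(TBDPS-oxy)prop-1-en-2-yl]-6-ethenyl-3-methylidenehexahydro-1-benzofuran-2(3H)-one | C=C[C@]1(CO[Si](c2ccccc2)(c2ccccc2)C(C)(C)C)C[C@H](O[Si](C)(C)C(C)(C)C)[C@H]2C(=C)C(=O)O[C@@H]2[C@H]1C(=C)CO[Si](c2ccccc2)(c2ccccc2)C(C)(C)C | intermediate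
27 | (3aR,4S,6R,7S,7aR)-6-[(TBDPS-oxy)methyl]-7-[3-(TBDPS-oxy)prop-1-en-2-yl]-6-ethenyl-4-hydroxy-3-methylidenehexahydro-1-benzofuran-2(3H)-one | C=C[C@]1(CO[Si](c2ccccc2)(c2ccccc2)C(C)(C)C)C[C@H](O)[C@H]2C(=C)C(=O)O[C@@H]2[C@H]1C(=C)CO[Si](c2ccccc2)(c2ccccc2)C(C)(C)C | intermediate
28 | (2E)-but-2-enal | C/C=C/C=O | starting material
29 | (2Z)-2-iodobut-2-enal | C/C=C(\I)C=O | intermediate
30 | (2Z)-2-iodobut-2-en-1-ol | C/C=C(\I)CO | intermediate
31 | tert-butyl{[(2Z)-2-iodobut-2-en-1-yl]oxy}dimethylsilane | C/C=C(\I)CO[Si](C)(C)C(C)(C)C | intermediate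
32 | methyl (2Z)-2-[(TBS-oxy)methyl]but-2-enoate | C/C=C(\C(=O)OC)CO[Si](C)(C)C(C)(C)C | intermediate
33 | (2Z)-2-[(TBS-oxy)methyl]but-2-enoic acid | C/C=C(\C(=O)O)CO[Si](C)(C)C(C)(C)C | intermediate
34 | (3aR,4S,6R,7S,7aR)-6-[(TBDPS-oxy)methyl]-7-[3-(TBDPS-oxy)prop-1-en-2-yl]-6-ethenyl-3-methylidene-2-oxooctahydro-1-benzofuran-4-yl (2Z)-2-[(TBS-oxy)methyl]but-2-enoate | C=C[C@]1(CO[Si](c2ccccc2)(c2ccccc2)C(C)(C)C)C[C@H](OC(=O)/C(=C\C)CO[Si](C)(C)C(C)(C)C)[C@H]2C(=C)C(=O)O[C@@H]2[C@H]1C(=C)CO[Si](c2ccccc2)(c2ccccc2)C(C)(C)C | intermediate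
35 | (3aR,4S,6R,7S,7aR)-6-ethenyl-6-(hydroxymethyl)-7-(3-hydroxyprop-1-en-2-yl)-3-methylidene-2-oxooctahydro-1-benzofuran-4-yl (2Z)-2-(hydroxymethyl)but-2-enoate | C=C[C@]1(CO)C[C@H](OC(=O)/C(=C\C)CO)[C@H]2C(=C)C(=O)O[C@@H]2[C@H]1C(=C)CO | target

**Step count and risks**

Total step count: 27. Longest linear sequence: 17 (steps 1–4, 8, 9, 12–20, 26, 27); the other branches are steps 5–7, 10–11 and 21–25.

The three steps most likely to fail:

Step 17 (the proposed new ring closure). The ionised allyl unit may be over-reduced, the free C15 hydroxyl may be ionised a second time and close a methylene-tetrahydrofuran onto the C6 oxygen, or allyl transfer to boron may be slow at the neopentyl-like terminus. The fallback uses known chemistry, sets out from 20 and comes back at 23. Treating 20 with one equivalent of TBDPSCl and imidazole (statistical, unreacted 20 recycled) gives the mono-silylated allylic alcohol F4 as a mixture of alkene isomers, which does not matter. N-chlorosuccinimide and Me2S (Corey–Kim chlorination, aldehyde tolerated) convert it into the allylic chloride F5. CrCl2 (4 equiv) with LiI (cat.) in THF then closes the ring by an intramolecular Nozaki–Hiyama allylation through the same chair transition state, giving the cyclohexanol tert-butyl ester F6. Camphorsulfonic acid in toluene lactonises F6 to 23, so step 18 is not needed.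

Step 8 (enantioselective SN2′ coupling). The two CH2X groups on the alkene are similar in size, so the enantiomeric excess may be low, and the trisubstituted alkenyl boronate may transfer slowly. The fallback sets out from 6 and 10 and comes back at 16; it replaces catalyst control by resolution on the auxiliary. An achiral copper catalyst (CuCl, 1,3-bis(2,4,6-trimethylphenyl)imidazolium chloride, NaOMe, THF, 40 °C) gives the racemic diene acetal F1. TESOTf/2,4,6-collidine then water gives the racemic aldehyde F2. The aldol of step 12 with 15 fixes C7 and C8 absolutely in both products, so 16 and its C10 epimer F3 are diastereomers and are separated by chromatography (at most half of the material is used).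

Step 26 (esterification). The Z acyl group can isomerise to the E isomer through the activated acyl species, and the C8 hydroxyl is hindered. The fallback sets out from 27 and the vinyl iodide 31 and comes back at 34. Palladium-catalysed alkoxycarbonylation (Pd(OAc)2, Xantphos, CO 1 atm, Et3N, toluene, 70 °C) builds the ester from the acylpalladium species formed by stereoretentive oxidative addition and CO insertion, so the acid is never activated; this fallback makes no new compound (F0).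

**Further compounds**

F1 | step 8 | racemic 2-{2-[(TBDPS-oxy)methyl]-2-[(2,2-dimethyl-1,3-dioxan-5-ylidene)methyl]but-3-en-1-yl}-1,3-dioxolane | C=CC(C=C1COC(C)(C)OC1)(CO[Si](c1ccccc1)(c1ccccc1)C(C)(C)C)CC1OCCO1
F2 | step 8 | racemic 3-[(TBDPS-oxy)methyl]-3-[(2,2-dimethyl-1,3-dioxan-5-ylidene)methyl]pent-4-enal | C=CC(C=C1COC(C)(C)OC1)(CO[Si](c1ccccc1)(c1ccccc1)C(C)(C)C)CC=O
F3 | step 8 | tert-butyl (3R,4S,6S)-3-{[(4R)-4-benzyl-2-oxo-1,3-oxazolidin-3-yl]carbonyl}-6-[(TBDPS-oxy)methyl]-6-[(2,2-dimethyl-1,3-dioxan-5-ylidene)methyl]-4-hydroxyoct-7-enoate (6-epimer of 16) | C=C[C@@](C=C1COC(C)(C)OC1)(CO[Si](c1ccccc1)(c1ccccc1)C(C)(C)C)C[C@H](O)[C@@H](CC(=O)OC(C)(C)C)C(=O)N1C(=O)OC[C@H]1Cc1ccccc1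
F4 | step 17 | tert-butyl (3R,4S,6R)-4-(TBS-oxy)-6-[(TBDPS-oxy)methyl]-3-formyl-6-{3-hydroxy-2-[(TBDPS-oxy)methyl]prop-1-en-1-yl}oct-7-enoate (alkene isomer mixture) | C=C[C@](C=C(CO)CO[Si](c1ccccc1)(c1ccccc1)C(C)(C)C)(CO[Si](c1ccccc1)(c1ccccc1)C(C)(C)C)C[C@H](O[Si](C)(C)C(C)(C)C)[C@@H](CC(=O)OC(C)(C)C)C=O
F5 | step 17 | tert-butyl (3R,4S,6R)-4-(TBS-oxy)-6-[(TBDPS-oxy)methyl]-6-{3-chloro-2-[(TBDPS-oxy)methyl]prop-1-en-1-yl}-3-formyloct-7-enoate (alkene isomer mixture) | C=C[C@](C=C(CCl)CO[Si](c1ccccc1)(c1ccccc1)C(C)(C)C)(CO[Si](c1ccccc1)(c1ccccc1)C(C)(C)C)C[C@H](O[Si](C)(C)C(C)(C)C)[C@@H](CC(=O)OC(C)(C)C)C=O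
F6 | step 17 | tert-butyl 2-[(1S,2R,3S,4R,6S)-6-(TBS-oxy)-4-[(TBDPS-oxy)methyl]-3-[3-(TBDPS-oxy)prop-1-en-2-yl]-4-ethenyl-2-hydroxycyclohexyl]acetate | C=C[C@]1(CO[Si](c2ccccc2)(c2ccccc2)C(C)(C)C)C[C@H](O[Si](C)(C)C(C)(C)C)[C@@H](CC(=O)OC(C)(C)C)[C@H](O)[C@H]1C(=C)CO[Si](c2ccccc2)(c2ccccc2)C(C)(C)C
F0 | step 26 | none | none
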